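**Strategy.** The six-membered ring C1–C6 is treated as a masked 2-amido-p-quinone: oxygen on C1 and C4 across the ring, nitrogen on C2, and C5–C6 as a former alkene. That pattern maps onto a 4-methoxy-4-vinylcyclobutenone, whose carbonyl and carbinol carbons become C4 and C1, whose ring alkene becomes C3=C2 and whose vinyl group becomes C5–C6. Heating opens the four-membered ring to a dienylketene that closes to the benzenoid ring in one operation, with the two oxygens already differentiated (phenol at C4, methyl ether at C1). Oxidation to the quinone monoketal, asymmetric epoxidation, dienyllithium addition and a Stille coupling finish the target.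

Key step: step 6

Ring numbering used throughout: C1 = ring carbonyl carbon of the target, C2 = N-bearing carbon, C3 = ring CH, C4 = carbinol carbon, C5 and C6 = epoxide carbons (C5 next to C4). In this numbering the target is (4R,5S,6R), with the C4 hydroxyl syn to the epoxide oxygen.

Assumption: one of the two pseudo-enantiomeric cinchona salts is taken to favour the (5S,6R) epoxide in step 8; the choice between them is fixed in a first screen.

Assumption: (E)-3-bromoacrylic acid, diisopropyl squarate and (E)-1,2-bis(tributylstannyl)ethene are taken as purchasable.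

**Step 1**
Reactants: 1 cyclohexanecarbaldehyde; 2 triethyl (E)-4-phosphonocrotonate
Product: 3 ethyl (2E,4E)-5-cyclohexylpenta-2,4-dienoate
Conditions: LiN(SiMe3)2, THF, −78 → 0 °C
Reagents that add atoms: none
Why: Horner–Wadsworth–Emmons olefination with a vinylogous phosphonate; the stabilised anion should form the new C4=C5 bond E, and the C2=C3 bond is already E in the reagent.

**Step 2**
Reactants: 3 ethyl (2E,4E)-5-cyclohexylpenta-2,4-dienoate
Product: 4 (2E,4E)-5-cyclohexylpenta-2,4-dienamide
Conditions: AlMe3, NH4Cl, toluene, 0 → 50 °C; aq. HCl work-up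
Reagents that add atoms: ammonium chloride, [NH4+].[Cl-]
Why: Aluminium amide aminolysis of an ester (Weinreb-type amidation); the reagent attacks only the ester carbonyl, so the diene geometry should be kept.

**Step 3**
Reactants: 5 diisopropyl squarate
Product: 7 3-isopropoxycyclobut-3-ene-1,2-dione, via hydroxycyclobutenone 6 (not isolated)
Conditions: LiAlH(OtBu)3, THF, −78 → 0 °C; then conc. HCl, CH2Cl2, rt
Reagents that add atoms: water, O
Why: Chemoselective 1,2-hydride reduction of one carbonyl, then acid-induced ionisation of the allylic carbinol and hydrolysis of the alkoxy-stabilised cation (1,3-carbonyl transposition) should leave the monoalkoxy dione.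

**Step 4**
Reactants: 7 3-isopropoxycyclobut-3-ene-1,2-dione
Product: 9 3-isopropoxy-4-methoxy-4-vinylcyclobut-2-en-1-one (racemic), via lithium alkoxide 8 (not isolated)
Conditions: Bu3SnCH=CH2, n-BuLi, THF, −78 → 0 °C, then −78 °C; add 7, −78 °C; MeOTf, −78 → 0 °C
Reagents that add atoms: tributyl(vinyl)stannane, C=C[Sn](CCCC)(CCCC)CCCC; methyl trifluoromethanesulfonate, COS(=O)(=O)C(F)(F)F
Why: 1,2-Addition of vinyllithium to the more electrophilic carbonyl (the one next to the isopropoxy-bearing carbon; the other is deactivated as a vinylogous ester), then O-alkylation of the alkoxide; the racemic stereocentre is erased in step 6.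

**Step 5**
Reactants: 9 3-isopropoxy-4-methoxy-4-vinylcyclobut-2-en-1-one; 4 (2E,4E)-5-cyclohexylpenta-2,4-dienamide
Product: 10 (2E,4E)-5-cyclohexyl-N-(4-methoxy-3-oxo-4-vinylcyclobut-1-en-1-yl)penta-2,4-dienamide (racemic)
Conditions: NaH, THF, 0 °C → rt; aq. NH4Cl
Reagents that add atoms: none
Why: Addition–elimination (vinylogous acyl substitution) of the sodium amidate at the β-carbon of the strained vinylogous ester should exchange isopropoxide for the amide nitrogen.

**Step 6**
Reactants: 10 (2E,4E)-5-cyclohexyl-N-(4-methoxy-3-oxo-4-vinylcyclobut-1-en-1-yl)penta-2,4-dienamide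
Product: 13 (2E,4E)-5-cyclohexyl-N-(5-hydroxy-2-methoxyphenyl)penta-2,4-dienamide, via dienylketene 11 (not isolated), via cyclohexa-2,4-dienone 12 (not isolated)
Conditions: p-xylene (0.02 M, degassed), reflux (138 °C), Ar
Reagents that add atoms: none
Why: Thermal conrotatory 4π-electrocyclic opening of the cyclobutenone C(=O)–C(OMe) bond gives dienylketene 11, whose 6π-electrocyclisation joins the ketene carbon to the vinyl terminus and whose product 12 tautomerises to the phenol, so the four-membered ring grows by the two vinyl carbons. The closest known reaction is the Moore rearrangement of 4-alkenyl-4-alkoxycyclobutenones to hydroquinone mono-ethers. The one ring closed forms by a 6π-disrotatory electrocyclisation of the (Z)-configured ketene. No stereocentre is created, and the racemic quaternary carbon of 10 becomes the aromatic C–OMe carbon. The step needs electrocyclisation to outrun capture of the ketene by the neighbouring amide carbonyl or by a hydroxyl group. Torquoselectivity should secure this, since the methoxy donor rotates outward and the vinyl group inward, which places the vinyl terminus next to the ketene as it forms, and the O-methyl cap removes the furanone pathway.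

**Step 7**
Reactants: 13 (2E,4E)-5-cyclohexyl-N-(5-hydroxy-2-methoxyphenyl)penta-2,4-dienamide
Product: 14 (2E,4E)-5-cyclohexyl-N-(6,6-dimethoxy-3-oxocyclohexa-1,4-dien-1-yl)penta-2,4-dienamide
Conditions: PhI(OAc)2, MeOH, 0 °C
Reagents that add atoms: methanol, CO
Why: Oxidative dearomatisation of a 4-methoxyphenol with a hypervalent iodine reagent; methanol adds at the methoxy-bearing para carbon, so the ketal forms at C1 next to the amide-bearing carbon and C4 is left as the free ketone.

**Step 8**
Reactants: 14 (2E,4E)-5-cyclohexyl-N-(6,6-dimethoxy-3-oxocyclohexa-1,4-dien-1-yl)penta-2,4-dienamide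
Product: 15 (2E,4E)-5-cyclohexyl-N-[(5S,6R)-5,6-epoxy-1,1-dimethoxy-4-oxocyclohex-2-en-2-yl]penta-2,4-dienamide
Conditions: t-BuOOH, NaOH (aq), N-benzylcinchoninium or N-benzylcinchonidinium chloride (10 mol %, one pseudo-enantiomer, selected for (5S,6R)-15), toluene, 0 °C → rt; recrystallisation
Reagents that add atoms: tert-butyl hydroperoxide, CC(C)(C)OO
Why: Weitz–Scheffer nucleophilic epoxidation under chiral phase-transfer catalysis; the peroxide anion attacks only the unsubstituted enone C5=C6 (the amido-substituted enone is deactivated), and the cinchona ion pair should select the enantiotopic face, setting C5 and C6 together as the cis-epoxide.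

**Step 9**
Reactants: 16 (E)-1,2-bis(tributylstannyl)ethene
Product: 17 (E)-1-iodo-2-(tributylstannyl)ethene
Conditions: I2 (1.0 equiv, slow addition), Et2O, 0 °C, dark; aq. Na2S2O3
Reagents that add atoms: iodine, II
Why: Iododestannylation (electrophilic ipso substitution at an alkenyl–tin bond) proceeds with retention of the E geometry, and the first iodine deactivates the remaining alkenylstannane, so the exchange should stop after one stannyl group.

**Step 10**
Reactants: 16 (E)-1,2-bis(tributylstannyl)ethene; 17 (E)-1-iodo-2-(tributylstannyl)ethene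
Product: 20 (1E,3E)-1,4-bis(tributylstannyl)buta-1,3-diene, via alkenyllithium 18 (not isolated), via alkenylzinc chloride 19 (not isolated)
Conditions: 16, n-BuLi, THF, −78 °C; ZnCl2, −78 → 0 °C; then 17, Pd(PPh3)4 (5 mol %), THF, 0 °C → rt, dark
Reagents that add atoms: none
Why: Tin–lithium exchange of one stannyl group, transmetalation to zinc and Negishi coupling with the alkenyl iodide; the alkenylzinc transmetalates to divalent palladium much faster than either carbon–tin bond, so both stannyl groups should survive, and each two-carbon partner keeps its E geometry.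

**Step 11**
Reactants: 15 (2E,4E)-5-cyclohexyl-N-[(5S,6R)-5,6-epoxy-1,1-dimethoxy-4-oxocyclohex-2-en-2-yl]penta-2,4-dienamide; 20 (1E,3E)-1,4-bis(tributylstannyl)buta-1,3-diene
Product: 22 (2E,4E)-5-cyclohexyl-N-{(4R,5S,6R)-5,6-epoxy-4-hydroxy-1,1-dimethoxy-4-[(1E,3E)-4-(tributylstannyl)buta-1,3-dien-1-yl]cyclohex-2-en-2-yl}penta-2,4-dienamide, via dienyllithium 21 (not isolated)
Conditions: 20, MeLi, THF, −78 → −20 °C; 15 pre-treated with LiN(SiMe3)2, THF, −78 °C; combine at −78 °C; aq. NH4Cl
Reagents that add atoms: none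
Why: Tin–lithium exchange, then 1,2-addition of the alkenyllithium to the C4 ketone; attack on the face opposite the epoxide oxygen should place the new hydroxyl syn to the epoxide (4R).

**Step 12**
Reactants: 22 (the dimethyl ketal adduct)
Product: 23 (2E,4E)-5-cyclohexyl-N-{(4R,5S,6R)-5,6-epoxy-4-hydroxy-1-oxo-4-[(1E,3E)-4-(tributylstannyl)buta-1,3-dien-1-yl]cyclohex-2-en-2-yl}penta-2,4-dienamide
Conditions: Montmorillonite K10, CH2Cl2, rt
Reagents that add atoms: water, O
Why: Mild acid-clay hydrolysis of the dimethyl ketal; at room temperature the epoxide, the tertiary allylic alcohol and the alkenylstannane should survive.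

**Step 13**
Reactants: 24 cyclopentane-1,3-dione
Product: 25 2-(hydroxyimino)cyclopentane-1,3-dione
Conditions: NaNO2, aq. HCl, 0 °C
Reagents that add atoms: sodium nitrite, [Na+].[O-]N=O
Why: Nitrosation of the active methylene of a 1,3-dione, which tautomerises to the oxime.

**Step 14**
Reactants: 25 2-(hydroxyimino)cyclopentane-1,3-dione
Product: 26 2-amino-3-hydroxycyclopent-2-en-1-one hydrochloride
Conditions: H2 (1 atm), Pd/C (10 wt %), HCl, MeOH, rt
Reagents that add atoms: hydrogen chloride, Cl
Why: Catalytic hydrogenation of an α-oximino ketone to the amine, held as its hydrochloride so that the aminodione does not self-condense.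

**Step 15**
Reactants: 27 (E)-3-bromoacrylic acid; 26 2-amino-3-hydroxycyclopent-2-en-1-one hydrochloride
Product: 29 (E)-3-bromo-N-(2-hydroxy-5-oxocyclopent-1-en-1-yl)acrylamide, via acid chloride 28 (not isolated)
Conditions: (COCl)2, DMF (cat.), CH2Cl2, 0 °C → rt, concentrate; then 26, Et3N, CH2Cl2/THF, −20 °C → rt
Reagents that add atoms: none
Why: Acid chloride formation and N-acylation of the amino-enol; any O-acylated material should migrate to nitrogen, and the E bromoalkene is untouched.

**Step 16**
Reactants: 23 (the stannyl dienyl epoxyquinol); 29 (E)-3-bromo-N-(2-hydroxy-5-oxocyclopent-1-en-1-yl)acrylamide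
Product: 30 the target, (2E,4E)-5-cyclohexyl-N-{(4R,5S,6R)-5,6-epoxy-4-hydroxy-4-[(1E,3E,5E)-7-[(2-hydroxy-5-oxocyclopent-1-en-1-yl)amino]-7-oxohepta-1,3,5-trien-1-yl]-1-oxocyclohex-2-en-2-yl}penta-2,4-dienamide
Conditions: PdCl2(MeCN)2 (5 mol %), DMF, rt, dark
Reagents that add atoms: none
Why: Stille coupling of an alkenylstannane with an alkenyl bromide, with retention of both alkene geometries; the neutral room-temperature conditions should tolerate the free OH and NH groups, the epoxide and the enone.

**Compound list**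

1 | cyclohexanecarbaldehyde | O=CC1CCCCC1 | starting material
2 | triethyl (E)-4-phosphonocrotonate | CCOC(=O)/C=C/CP(=O)(OCC)OCC | starting material
3 | ethyl (2E,4E)-5-cyclohexylpenta-2,4-dienoate | CCOC(=O)/C=C/C=C/C1CCCCC1 | intermediate
4 | (2E,4E)-5-cyclohexylpenta-2,4-dienamide | NC(=O)/C=C/C=C/C1CCCCC1 | intermediate
5 | diisopropyl squarate (3,4-diisopropoxycyclobut-3-ene-1,2-dione) | CC(C)OC1=C(OC(C)C)C(=O)C1=O | starting material
6 | 4-hydroxy-2,3-diisopropoxycyclobut-2-en-1-one (racemic) | CC(C)OC1=C(OC(C)C)C(O)C1=O | intermediate (not isolated)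
7 | 3-isopropoxycyclobut-3-ene-1,2-dione | CC(C)OC1=CC(=O)C1=O | intermediate
8 | lithium 2-isopropoxy-4-oxo-1-vinylcyclobut-2-en-1-olate (racemic) | [Li+].[O-]C1(C=C)C(OC(C)C)=CC1=O | intermediate (not isolated)
9 | 3-isopropoxy-4-methoxy-4-vinylcyclobut-2-en-1-one (racemic) | C=CC1(OC)C(OC(C)C)=CC1=O | intermediate
10 | (2E,4E)-5-cyclohexyl-N-(4-methoxy-3-oxo-4-vinylcyclobut-1-en-1-yl)penta-2,4-dienamide (racemic) | O=C(/C=C/C=C/C1CCCCC1)NC1=CC(=O)C1(OC)C=C | intermediate
11 | (2E,4E)-5-cyclohexyl-N-[(3Z)-4-methoxy-1-oxohexa-1,3,5-trien-3-yl]penta-2,4-dienamide (dienylketene) | O=C=C/C(NC(=O)/C=C/C=C/C1CCCCC1)=C(OC)\C=C | intermediate (not isolated)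
12 | (2E,4E)-5-cyclohexyl-N-(6-methoxy-3-oxocyclohexa-1,5-dien-1-yl)penta-2,4-dienamide | O=C(/C=C/C=C/C1CCCCC1)NC1=CC(=O)CC=C1OC | intermediate (not isolated)
13 | (2E,4E)-5-cyclohexyl-N-(5-hydroxy-2-methoxyphenyl)penta-2,4-dienamide | O=C(/C=C/C=C/C1CCCCC1)Nc1cc(O)ccc1OC | intermediate
14 | (2E,4E)-5-cyclohexyl-N-(6,6-dimethoxy-3-oxocyclohexa-1,4-dien-1-yl)penta-2,4-dienamide | O=C(/C=C/C=C/C1CCCCC1)NC1=CC(=O)C=CC1(OC)OC | intermediate
15 | (2E,4E)-5-cyclohexyl-N-[(5S,6R)-5,6-epoxy-1,1-dimethoxy-4-oxocyclohex-2-en-2-yl]penta-2,4-dienamide | O=C(/C=C/C=C/C1CCCCC1)NC1=CC(=O)[C@H]2O[C@H]2C1(OC)OC | intermediate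
16 | (E)-1,2-bis(tributylstannyl)ethene | CCCC[Sn](CCCC)(CCCC)/C=C/[Sn](CCCC)(CCCC)CCCC | starting material
17 | (E)-1-iodo-2-(tributylstannyl)ethene | CCCC[Sn](CCCC)(CCCC)/C=C/I | intermediate
18 | [(E)-2-(tributylstannyl)vinyl]lithium | [Li]/C=C/[Sn](CCCC)(CCCC)CCCC | intermediate (not isolated)
19 | [(E)-2-(tributylstannyl)vinyl]zinc chloride | Cl[Zn]/C=C/[Sn](CCCC)(CCCC)CCCC | intermediate (not isolated)
20 | (1E,3E)-1,4-bis(tributylstannyl)buta-1,3-diene | CCCC[Sn](CCCC)(CCCC)/C=C/C=C/[Sn](CCCC)(CCCC)CCCC | intermediate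
21 | [(1E,3E)-4-(tributylstannyl)buta-1,3-dien-1-yl]lithium | [Li]/C=C/C=C/[Sn](CCCC)(CCCC)CCCC | intermediate (not isolated)
22 | (2E,4E)-5-cyclohexyl-N-{(4R,5S,6R)-5,6-epoxy-4-hydroxy-1,1-dimethoxy-4-[(1E,3E)-4-(tributylstannyl)buta-1,3-dien-1-yl]cyclohex-2-en-2-yl}penta-2,4-dienamide | O=C(/C=C/C=C/C1CCCCC1)NC1=C[C@](O)(/C=C/C=C/[Sn](CCCC)(CCCC)CCCC)[C@H]2O[C@H]2C1(OC)OC | intermediate
23 | (2E,4E)-5-cyclohexyl-N-{(4R,5S,6R)-5,6-epoxy-4-hydroxy-1-oxo-4-[(1E,3E)-4-(tributylstannyl)buta-1,3-dien-1-yl]cyclohex-2-en-2-yl}penta-2,4-dienamide | O=C(/C=C/C=C/C1CCCCC1)NC1=C[C@](O)(/C=C/C=C/[Sn](CCCC)(CCCC)CCCC)[C@H]2O[C@H]2C1=O | intermediate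
24 | cyclopentane-1,3-dione | O=C1CCC(=O)C1 | starting material
25 | 2-(hydroxyimino)cyclopentane-1,3-dione | O=C1CCC(=O)C1=NO | intermediate
26 | 2-amino-3-hydroxycyclopent-2-en-1-one hydrochloride | NC1=C(O)CCC1=O.Cl | intermediate
27 | (E)-3-bromoacrylic acid | OC(=O)/C=C/Br | starting material
28 | (E)-3-bromoacryloyl chloride | ClC(=O)/C=C/Br | intermediate (not isolated)
29 | (E)-3-bromo-N-(2-hydroxy-5-oxocyclopent-1-en-1-yl)acrylamide | Br/C=C/C(=O)NC1=C(O)CCC1=O | intermediate
30 | (2E,4E)-5-cyclohexyl-N-{(4R,5S,6R)-5,6-epoxy-4-hydroxy-4-[(1E,3E,5E)-7-[(2-hydroxy-5-oxocyclopent-1-en-1-yl)amino]-7-oxohepta-1,3,5-trien-1-yl]-1-oxocyclohex-2-en-2-yl}penta-2,4-dienamide | O=C(/C=C/C=C/C1CCCCC1)NC1=C[C@](O)(/C=C/C=C/C=C/C(=O)NC2=C(O)CCC2=O)[C@H]2O[C@H]2C1=O | target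

**Step count.** Total: 16 steps. Longest linear sequence: 9 steps (steps 3, 4, 5, 6, 7, 8, 11, 12, 16 from diisopropyl squarate; the sequence 1, 2, 5, 6, 7, 8, 11, 12, 16 is equally long).

**Steps most likely to fail**

Step 6. The ketene may be intercepted by the neighbouring amide carbonyl (cyclisation to an oxazinone) or may oligomerise before it electrocyclises. The fallback carries the nitrogen without an acyl group through the same ring expansion and attaches the side chain afterwards. It sets out from 9. Exchange of the isopropoxy group with dibenzylamine (MeOH, rt) should give 3-(dibenzylamino)-4-methoxy-4-vinylcyclobut-2-en-1-one F4. Thermolysis in refluxing xylene should give 3-(dibenzylamino)-4-methoxyphenol F5. Hydrogenolysis (H2, Pd(OH)2/C, MeOH) should give 3-amino-4-methoxyphenol F6. AlMe3-mediated aminolysis of ester 3 by F6 (toluene, 60 °C) should acylate nitrogen selectively, and the route is rejoined at 13.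

Step 5. The amidate may add too slowly to the vinylogous ester, or attack the carbonyl and degrade the strained ring under basic conditions. The fallback splits the step into amine exchange and acylation. It sets out from 9 and from ester 3. Ammonia in methanol (rt) should convert 9 into 3-amino-4-methoxy-4-vinylcyclobut-2-en-1-one F1. Saponification of 3 (LiOH, THF/water) should give (2E,4E)-5-cyclohexylpenta-2,4-dienoic acid F2, and oxalyl chloride (cat. DMF, CH2Cl2) should convert it into (2E,4E)-5-cyclohexylpenta-2,4-dienoyl chloride F3. N-Acylation of F1 with F3 (pyridine, cat. DMAP, CH2Cl2, 0 °C) returns to the route at 10.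

Step 8. The phase-transfer ion pair may discriminate the two enone faces poorly, leaving material that recrystallisation cannot bring to a single enantiomer. The fallback replaces catalyst control by an auxiliary in the ketal. It sets out from 14. Transketalisation with (2S,4S)-pentane-2,4-diol (pyridinium p-toluenesulfonate, benzene, 50 °C) should give the spiro-ketal (2E,4E)-5-cyclohexyl-N-[1,1-((2S,4S)-pentane-2,4-diyldioxy)-4-oxocyclohexa-2,5-dien-2-yl]penta-2,4-dienamide F7. Its C2-symmetric dioxane makes the two faces of the C5=C6 enone diastereotopic. Nucleophilic epoxidation (t-BuOOH, DBU, CH2Cl2, 0 °C) should then favour one epoxide, the (5S,6R)-5,6-epoxide F8, which is separable from its diastereomer by chromatography; the diol enantiomer is chosen to match this sense. Addition of dienyllithium 21, made from 20 as in step 11, should give the (4R,5S,6R) carbinol F9. Hydrolysis of the ketal (Montmorillonite K10, wet CH2Cl2) rejoins the route at 23.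

**Further compounds**

F1 | step 5 | 3-amino-4-methoxy-4-vinylcyclobut-2-en-1-one (racemic) | NC1=CC(=O)C1(OC)C=C
F2 | step 5 | (2E,4E)-5-cyclohexylpenta-2,4-dienoic acid | OC(=O)/C=C/C=C/C1CCCCC1
F3 | step 5 | (2E,4E)-5-cyclohexylpenta-2,4-dienoyl chloride | ClC(=O)/C=C/C=C/C1CCCCC1
F4 | step 6 | 3-(dibenzylamino)-4-methoxy-4-vinylcyclobut-2-en-1-one (racemic) | C=CC1(OC)C(N(Cc2ccccc2)Cc2ccccc2)=CC1=O
F5 | step 6 | 3-(dibenzylamino)-4-methoxyphenol | COc1ccc(O)cc1N(Cc1ccccc1)Cc1ccccc1
F6 | step 6 | 3-amino-4-methoxyphenol | COc1ccc(O)cc1N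
F7 | step 8 | (2E,4E)-5-cyclohexyl-N-[1,1-((2S,4S)-pentane-2,4-diyldioxy)-4-oxocyclohexa-2,5-dien-2-yl]penta-2,4-dienamide | O=C(/C=C/C=C/C1CCCCC1)NC1=CC(=O)C=CC12O[C@@H](C)C[C@H](C)O2
F8 | step 8 | (2E,4E)-5-cyclohexyl-N-[(5S,6R)-5,6-epoxy-1,1-((2S,4S)-pentane-2,4-diyldioxy)-4-oxocyclohex-2-en-2-yl]penta-2,4-dienamide | O=C(/C=C/C=C/C1CCCCC1)NC1=CC(=O)[C@H]2O[C@H]2C12O[C@@H](C)C[C@H](C)O2
F9 | step 8 | (2E,4E)-5-cyclohexyl-N-{(4R,5S,6R)-5,6-epoxy-4-hydroxy-1,1-((2S,4S)-pentane-2,4-diyldioxy)-4-[(1E,3E)-4-(tributylstannyl)buta-1,3-dien-1-yl]cyclohex-2-en-2-yl}penta-2,4-dienamide | O=C(/C=C/C=C/C1CCCCC1)NC1=C[C@](O)(/C=C/C=C/[Sn](CCCC)(CCCC)CCCC)[C@H]2O[C@H]2C12O[C@@H](C)C[C@H](C)O2
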